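Temperature and time are what separate these flasks: Thursday's is Monday's with its first 12 h spent cold. Ring is an intermediate, made from substrate and lost further on, so those extra hot hours in Monday's may cost ring.

| flask | substrate | temperature | remark | time |
|---|---|---|---|---|
| west | 0.39 M | 30 °C | run made earlier |  |
| north | 0.58 M | 60 °C | run made earlier |  |
| Monday's | 0.77 M | 85 °C |  | 25 h |
| Thursday's | 0.77 M |  | at 35 °C until 12 h, from then on at 85 °C | 25 h |
| Wednesday's | 0.77 M | 60 °C |  | 25 h |
| Friday's | 0.77 M | 35 °C |  | 25 h |

| run | time / h | ring / % | substrate / % |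
|---|---|---|---|
| west | 30.0 | 0.6 | 93.5 |
| west | 60.0 | 2.0 | 86.3 |
| west | 96.0 | 3.5 | 82.3 |
| west | 120 | 4.4 | 78.7 |
| west | 144 | 4.0 | 73.6 |
| west | 192 | 6.2 | 68.9 |
| west | 240 | 6.7 | 62.5 |
| north | 6.00 | 10.0 | 56.9 |
| north | 15.0 | 19.0 | 31.6 |
| north | 20.0 | 23.4 | 24.8 |
| north | 30.0 | 26.1 | 17.1 |
| north | 40.0 | 28.0 | 15.3 |
| north | 48.0 | 25.8 | 14.0 |

(scatter of a reading: 1 percentage point)

1. the flask with the highest amount of ring, in percent of the substrate charged ("all alike" if they lie within 1.5 percentage points) (Monday's / Thursday's / Wednesday's / Friday's / all alike)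
2. final ring, as a percentage of the substrate charged, in Monday's
3. final ring, as a percentage of the substrate charged, in Thursday's
4. final ring, as a percentage of the substrate charged, in Wednesday's
5. final ring, as a percentage of the substrate charged, in Friday's



I carry one quantity, Λ: the decades of ring lost per hour at 85 °C, a decade being a factor of 10. First I need the speed-up. Let H be the decades gained from north to 85 °C. I take H from ring's early making, assume that ring's loss speeds up alike, and carry the west-to-north step along the scale of reciprocal absolute temperature: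

H = 1.78 × 0.705 = 1.25

North's first reading gives the first-order making constant per unit of substrate, m = 0.0212 h⁻¹. Between 30.0 h and 48.0 h, north's ring stays flat within the scatter. That gives two readings of its loss constant k at 60 °C.

From above, making balances loss, so k = m × substrate/ring:

k = 0.0127 h⁻¹

From below, I allow ring to go on rising at the pace read from 30.0 h to 40.0 h, so loss is making minus that rise:

k = 0.00570 h⁻¹

Both carry the scatter. Multiplying by 10^H and dividing by ln(10) gives the bounds on Λ, the ring's decay in decades per hour at 85 °C:

Λ from 0.0443 h⁻¹ to 0.0989 h⁻¹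

At west's pace, the cold hours give 0.335% ring, so I count them as lost time. Substrate's half-life by making at 85 °C is 1.82 h, far shorter than Thursday's 13.0 h hot. Both flasks should therefore be past their peak, and Thursday's over Monday's is 10^(Λ × 12 h):

ratio from 3.40 to 15.4

The forecast differs: Monday's most, with 38%, 37%, 20% and 1.7% in the order asked, reading “assuming the ring survives; north shows no clear decay”. Its ratio of 0.974 lies below my bracket.

The flasks give 7.17%, 25.8%, 22.5% and 1.77% in that order, so Thursday's holds most. The true ratio, 3.60, falls inside the bracket, above its lower end and below its upper end.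

    2 substrate ⇌ open dimer (K = 6.10 M⁻¹, k = 6.24 × 10⁻⁶ M⁻¹ s⁻¹, Ea = 90.0 kJ mol⁻¹, ΔH = −56.0 kJ mol⁻¹)
    substrate ⇌ dormant form (K = 1.90, k = 1.58 × 10⁻⁵ s⁻¹, Ea = 112 kJ mol⁻¹, ΔH = −34.0 kJ mol⁻¹)
    substrate → ring (k = 6.89 × 10⁻⁶ s⁻¹, Ea = 119 kJ mol⁻¹)
    ring → over-reaction product (k = 2.35 × 10⁻⁶ s⁻¹, Ea = 113 kJ mol⁻¹)
    (constants at 60 °C)

In Thursday's, ring is made 1.97 times as fast as it is used up at 14.4 h, but at 25.0 h the same ratio is 0.382, less than one, so its ring is falling at the asked time. The neighbour left as Thursday's until 4.0 d has 71.0 h more hot, which at the lower Λ take 3.14 decades off ring, and it reads 0%.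

(The readings are simulated on assumed constants; scatter was added.)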